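## The problem

The target (30) is a twelve-carbon acyl chain (C1'–C12', C1' being the ketone carbon) joined through the exocyclic C3–C1' bond to its only ring, a (6R)-4-hydroxy-6-methyl-5,6-dihydro-2H-pyran-2-one (O1, C2–C6). Ring and chain meet in an enolised tricarbonyl, so no ring fusion has to be built. The chain carries an (E)-C6'=C7' alkene, a carboxyl branch on C8', a methyl branch on C4' and a (2S)-2-methylbutyl terminus. The four stereocentres C6 (R), C4' (R), C8' (S) and C10' (S) are insulated from one another by methylene groups or the alkene, so none can direct another. Each must be bought or set by a reagent, and each must be secured at a stage where an epimer can still be removed or at least measured. C8' is the delicate centre: it is allylic and α to the carboxyl, so base can epimerise it or pull the alkene into conjugation, and as an ester it could not sit next to carbanion chemistry at C7'. The 3-acyl-4-hydroxypyranone is acidic and chelating, its lactone is opened by hard nucleophiles, and its enol carbons are open to electrophilic oxidants, so it should arrive late. The feature that makes the key step possible is the C1'–C6' segment: six carbons in a row, oxidised at both ends, with the methyl branch in the middle at C4'. Joined end to end, these are the ring carbons of 4-methylcyclohexanone (1), where C4' lies on a mirror plane; oxygen insertion into one of the two enantiotopic C(=O)–CH2 bonds makes C4' stereogenic and leaves C1' as an acyl carbon and C6' as a carbinol.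

## Retrosynthesis

**C8' carboxyl to hydroxymethyl (30 ⇒ 28 ⇒ 27).** No skeletal bond is cut; the carboxyl is traced back through aldehyde 29 to alcohol 28 and its silyl ether 27. A C8' ester would make C8'–H acidic and would place a leaving group β to any C7' carbanion, whereas a CH2OSi group is inert to base. The forward oxidation must spare the enol and must not epimerise C8' at the aldehyde stage.

**Ring from chain (27 ⇒ 25 + 23).** The C3–C1' bond is cut. This separates the only ring from the chain at a bond that acyl transfer can make, and it keeps the tricarbonyl out of all earlier steps. Opening the ring instead (C3–C4) would need an alkoxide-mediated condensation on the complete chain. The precursors are the simple acid 25 and the six-carbon dione 23. The forward step must deliver C- rather than O-acylation, which is met by O-acylation through 26 followed by acyl migration.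

**The alkene (25 ⇐ 24 ⇒ 18 + 5).** The C6'=C7' double bond is cut. It is the natural seam: it lies between the two chain stereocentres and divides the chain into two pieces of similar size. A Julia–Kocienski olefination is chosen for its E preference. The sulfone is placed on C7' (18) and the aldehyde on C6' (5), for two reasons:
- the methyl ester then sits on the electrophile, where the carbanion meets an aldehyde first and cannot close a six-membered β-keto sulfone onto its own ester;
- no aldehyde with an α-stereocentre is needed.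

**The key cut (5 ⇒ 4 ⇒ 3 ⇒ 1).** Aldehyde 5 comes from hydroxy ester 4, which is the methanolysis product of lactone 3. Lactone 3 is ketone 1 with one oxygen inserted between C1' and C6'. The precursor is an achiral bulk ketone with no functional group to protect. The forward reaction must distinguish two enantiotopic ring bonds by catalyst control alone.

**The C7'–C12' piece (18 ⇒ 17 ⇒ 16 ⇒ 15 ⇒ 14 ⇒ 13 ⇒ 10 + 11; 10 ⇒ 8 ⇒ 6 + 7).**
- Sulfone 18 is traced through sulfide 17 to alcohol 16, a 2-substituted propane-1,3-diol whose two arms differ only in the silyl group.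
- 16 comes from imide 15 by reductive removal of the auxiliary, 15 from 14 by silylation, and 14 from 13 by cutting the C8'–CH2O bond (hydroxymethylation of an oxazolidinone enolate).
- An auxiliary is preferred to a catalytic method here because the minor diastereomer can be removed at the imide stage.
- Imide 13 is acid 10 on auxiliary 11, and 10 is bromide 6 extended by two carbons with malonate 7 through 8 (C8'–C9' bond).

**The ring piece (23 ⇒ 21 ⇒ 19 + 20).** The lactone C–O bond and the C3–C4 bond of the dione are cut. This leads to the δ-hydroxy-β-keto ester 21 and on to methyl (R)-3-hydroxybutanoate 19 and tert-butyl acetate 20. C6 is bought, and its C–O bond is never broken.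

## Roads not taken

**Alternative 1:** The cut removes the C8'–CH2OH bond and, with it, the alkene. In the forward sense, tin–lithium exchange on the (Z)-allylic stannylmethyl ether A2 triggers a [2,3]-Wittig shift to the homoallylic alcohol A1.
- Merits: one stereospecific event sets C8', its one-carbon handle and the (E)-alkene by chirality transfer from the C6' carbinol. The C1'–C6' carbons with C4' come from (R)-citronellal A3, so the enantiopurity of C4' is bought rather than earned by catalysis; in this respect the road is better than the chosen one.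
- Weak points: A2 needs an (S)-configured carbinol beside a (Z)-alkene, a stereocentre made only to be destroyed. Tributyltin is used in stoichiometric amount, and a [1,2]-shift can compete. A1 then needs two oxidative operations: CH2OH to CO2H, and cleavage of the trisubstituted terminal alkene in the presence of the C6'=C7' alkene. The sequence is linear.
- Comparison: the chosen plan offers convergence, no tin, no sacrificial stereocentre, and chain ends that leave the key step already differentiated. It must accept that C4' rests on the selectivity of one catalytic step.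

**Alternative 2:** The cut is the ring bond C3–C4. The β-keto ester carbon of the acyclic diester A5 attacks the methyl ester in a Lacey–Dieckmann closure to give the tert-butyl ester A4 of the target.
- Merits: no O-to-C acyl migration is needed, the tricarbonyl appears only in the last carbon–carbon bond-forming step, and the C8' carboxyl is carried as an ester, so there is no late oxidation. On this last point it is better than the chosen plan.
- Weak points: the alkoxide base can expel the β-acyloxy group from the butanoate part (E1cB), and it meets C8' while this is α to an ester and allylic. The β-keto ester must first be built on the whole chain. The disconnection does not address C4' or the alkene.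
- Comparison: the chosen plan joins ring and chain in one operation under amine base and keeps C8' at the alcohol level until the end. It pays with a late oxidation. The Dieckmann logic is kept as the fallback for step 16.

**Alternative 3:** The cut is a C2'=C3' double bond that the target does not contain. The dianion of phosphonate A7 condenses with aldehyde A8 to give the 2',3'-didehydro ester A6.
- Merits: it is the most convergent road, the heterocycle is made in advance, and the olefination is a standard Horner–Wadsworth–Emmons reaction; it is superior in convergence.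
- Weak points: in A8 the C4' centre is α to an aldehyde, and in A6 it is γ to an enone, so it can be lost twice. The extra alkene must later be reduced selectively in the presence of C6'=C7' and a chelating tricarbonyl. C4' would have to be made as an α-methyl aldehyde, so the origin in a bulk ketone is given up.
- Comparison: the chosen plan has more steps after fragment union, but C4' is never adjacent to a carbonyl or an alkene and no extra reduction is required.

Key step: step 1

Remark on the chemistry: the 3-acyl-4-hydroxypyranone is written throughout as the enol tautomer of the target SMILES; its tautomers are one compound and C3 carries no stereochemical information.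

## Route

Step 1
Reactants: 1 4-methylcyclohexanone
Product: 3 (5R)-5-methyloxepan-2-one, via Criegee perester adduct 2 (not isolated)
Conditions: Sc(OTf)3 (5 mol %), chiral N,N'-dioxide ligand (6 mol %, enantiomer leading to the (R)-lactone), mCPBA (1.1 equiv), EtOAc, −20 °C
Reagents that add atoms: 3-chloroperbenzoic acid (mCPBA), OOC(=O)c1cccc(Cl)c1
Why: Sc(OTf)3 held in the chiral N,N'-dioxide pocket activates the carbonyl of 1, the peracid adds to give the Criegee adduct 2, and one α-methylene migrates from carbon to oxygen with loss of 3-chlorobenzoate. The closest known reaction type is the catalytic enantioselective Baeyer–Villiger desymmetrisation of 4-substituted cyclohexanones with chiral N,N'-dioxide–Sc(OTf)3 complexes and a peracid, paralleled by Baeyer–Villiger monooxygenases. No ring is closed: the six-membered carbocycle is enlarged to the seven-membered lactone by a 1,2-shift, so no ring-closure mode has to be met. The new stereocentre is C5 of 3 (C4' of the target); it is a prochiral carbon on the mirror plane of 1 and becomes stereogenic because the two ring arms are made different. Its configuration is fixed by the catalyst alone, which decides which of the two enantiotopic C(=O)–CH2 bonds lies antiperiplanar to the O–O bond of the bound adduct and therefore migrates. The selectivity needed is enantiotopic-group selectivity; regioselectivity is no issue because both migrating groups are identical primary carbons, and the equatorial methyl group locks one chair so that the catalyst meets a single conformer. The ligand enantiomer is the one that leads to the (R)-lactone; a monooxygenase that favours the same lactone would have to be identified by a screen and is not used. The enantiomeric purity is to be assayed on 3 by chiral gas chromatography before material is carried on, because C4' has no neighbour that would allow an epimer to be removed later.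

Step 2
Reactants: 3 (5R)-5-methyloxepan-2-one
Product: 4 methyl (4R)-6-hydroxy-4-methylhexanoate
Conditions: MeOH, K2CO3 (0.1 equiv), 0 °C → rt; AcOH quench
Reagents that add atoms: methanol, CO
Why: Base-catalysed transesterification (lactone methanolysis); relief of the strain of the seven-membered lactone and the excess of methanol hold the equilibrium on the side of the open ester, and the crude ester is oxidised at once to forestall relactonisation.

Step 3
Reactants: 4 methyl (4R)-6-hydroxy-4-methylhexanoate
Product: 5 methyl (4R)-4-methyl-6-oxohexanoate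
Conditions: TEMPO (0.1 equiv), PhI(OAc)2 (1.1 equiv), CH2Cl2, rt
Reagents that add atoms: none
Why: Oxoammonium-mediated oxidation of a primary alcohol stops at the aldehyde in the absence of water; the ester is inert and C4' is β to the new carbonyl, so it cannot epimerise.

Step 4
Reactants: 6 (2S)-1-bromo-2-methylbutane; 7 diethyl malonate
Product: 8 diethyl 2-[(2S)-2-methylbutyl]propanedioate
Conditions: NaOEt, NaI (cat.), EtOH, reflux
Reagents that add atoms: none
Why: Malonic ester alkylation (SN2 at the primary carbon); the stereocentre is on the neighbouring carbon and takes no part, and iodide catalysis offsets the slower rate of a β-branched bromide.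

Step 5
Reactants: 8 diethyl 2-[(2S)-2-methylbutyl]propanedioate
Product: 10 (4S)-4-methylhexanoic acid, via 2-[(2S)-2-methylbutyl]propanedioic acid 9 (not isolated)
Conditions: KOH, EtOH/H2O, reflux; aq. H2SO4 to pH 1; then neat, 170 °C
Reagents that add atoms: potassium hydroxide, [K+].[OH-]
Why: Saponification followed by thermal decarboxylation of the malonic acid through the usual cyclic transition state; nothing in the molecule is sensitive to either stage.

Step 6
Reactants: 10 (4S)-4-methylhexanoic acid; 11 (4S)-4-benzyl-1,3-oxazolidin-2-one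
Product: 13 (4S)-4-benzyl-3-[(4S)-4-methylhexanoyl]-1,3-oxazolidin-2-one, via mixed pivalic anhydride 12 (not isolated)
Conditions: tBuCOCl, Et3N, THF, −20 °C; then 11, LiCl, −20 °C → rt
Reagents that add atoms: none
Why: Mixed-anhydride N-acylation of the oxazolidinone; the nucleophile attacks the less hindered carbonyl of 12, and LiCl/Et3N makes a strong base unnecessary.

Step 7
Reactants: 13 (4S)-4-benzyl-3-[(4S)-4-methylhexanoyl]-1,3-oxazolidin-2-one
Product: 14 (4S)-4-benzyl-3-[(2R,4S)-2-(hydroxymethyl)-4-methylhexanoyl]-1,3-oxazolidin-2-one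
Conditions: TiCl4, iPr2NEt, CH2Cl2, 0 °C; then 1,3,5-trioxane, TiCl4, 0 °C
Reagents that add atoms: 1,3,5-trioxane, C1OCOCO1
Why: Auxiliary-controlled hydroxymethylation of a titanium enolate: soft enolisation gives the chelated (Z)-enolate, and formaldehyde released from trioxane attacks the face opposite the benzyl group, which sets C8' as (2R) in 14. The minor diastereomer is removed here by chromatography or crystallisation, the last point at which a C8' epimer can be separated.

Step 8
Reactants: 14 (4S)-4-benzyl-3-[(2R,4S)-2-(hydroxymethyl)-4-methylhexanoyl]-1,3-oxazolidin-2-one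
Product: 15 (4S)-4-benzyl-3-[(2R,4S)-2-({[tert-butyl(dimethyl)silyl]oxy}methyl)-4-methylhexanoyl]-1,3-oxazolidin-2-one
Conditions: TBSCl, imidazole, CH2Cl2, rt
Reagents that add atoms: tert-butyl(chloro)dimethylsilane, CC(C)(C)[Si](C)(C)Cl
Why: Standard silylation of a primary alcohol; imidazole is too weak a base to cause retro-aldol cleavage or epimerisation α to the imide.

Step 9
Reactants: 15 (4S)-4-benzyl-3-[(2R,4S)-2-({[tert-butyl(dimethyl)silyl]oxy}methyl)-4-methylhexanoyl]-1,3-oxazolidin-2-one
Product: 16 (2S,4S)-2-({[tert-butyl(dimethyl)silyl]oxy}methyl)-4-methylhexan-1-ol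
Conditions: LiBH4, MeOH (1 equiv), Et2O, 0 °C; aq. NH4Cl
Reagents that add atoms: none
Why: Reductive cleavage of the N-acyl oxazolidinone at the exocyclic carbonyl with recovery of 11; the change of descriptor reflects priorities only. The reaction is kept cold and quenched promptly, because a 1,3-silyl shift between the two CH2O arms would invert C8'.

Step 10
Reactants: 16 (2S,4S)-2-({[tert-butyl(dimethyl)silyl]oxy}methyl)-4-methylhexan-1-ol
Product: 17 5-{[(2R,4S)-2-({[tert-butyl(dimethyl)silyl]oxy}methyl)-4-methylhexyl]sulfanyl}-1-phenyl-1H-tetrazole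
Conditions: 1-phenyl-1H-tetrazole-5-thiol, PPh3, DIAD, THF, 0 °C → rt
Reagents that add atoms: 1-phenyl-1H-tetrazole-5-thiol, Sc1nnnn1-c1ccccc1
Why: Mitsunobu thioetherification at a primary carbon; the neutral conditions exclude silyl migration, and the stereocentre is not at the reacting carbon.

Step 11
Reactants: 17 5-{[(2R,4S)-2-({[tert-butyl(dimethyl)silyl]oxy}methyl)-4-methylhexyl]sulfanyl}-1-phenyl-1H-tetrazole
Product: 18 5-{[(2R,4S)-2-({[tert-butyl(dimethyl)silyl]oxy}methyl)-4-methylhexyl]sulfonyl}-1-phenyl-1H-tetrazole
Conditions: (NH4)6Mo7O24·4H2O (10 mol %), 30% H2O2, EtOH, 0 °C → rt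
Reagents that add atoms: hydrogen peroxide, OO
Why: Molybdate-catalysed peroxide oxidation of the sulfide to the sulfone, the usual entry to tetrazolyl sulfones; silyl ether and tetrazole are tolerated.

Step 12
Reactants: 19 methyl (3R)-3-hydroxybutanoate; 20 tert-butyl acetate
Product: 21 tert-butyl (5R)-5-hydroxy-3-oxohexanoate
Conditions: LiN(iPr)2 (3.6 equiv), 20 (3.5 equiv), THF, −78 °C; then 19, −78 → −20 °C; aq. NH4Cl
Reagents that add atoms: none
Why: Crossed Claisen condensation of the methyl ester with the lithium enolate of 20; the excess enolate covers the free hydroxyl and the acidic product, and the carbinol centre is not involved.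

Step 13
Reactants: 21 tert-butyl (5R)-5-hydroxy-3-oxohexanoate
Product: 23 (6R)-6-methyloxane-2,4-dione, via (5R)-5-hydroxy-3-oxohexanoic acid 22 (not isolated)
Conditions: CF3CO2H, CH2Cl2, rt
Reagents that add atoms: none
Why: Acidolysis of the tert-butyl ester and spontaneous lactonisation of the δ-hydroxy-β-keto acid; the C–O bond at the stereocentre is not broken, so C6 is retained.

Step 14
Reactants: 18 5-{[(2R,4S)-2-({[tert-butyl(dimethyl)silyl]oxy}methyl)-4-methylhexyl]sulfonyl}-1-phenyl-1H-tetrazole; 5 methyl (4R)-4-methyl-6-oxohexanoate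
Product: 24 methyl (4R,6E,8S,10S)-8-({[tert-butyl(dimethyl)silyl]oxy}methyl)-4,10-dimethyldodec-6-enoate
Conditions: KN(SiMe3)2, DME, −55 °C, 30 min; then 5, −55 °C → rt
Reagents that add atoms: none
Why: Julia–Kocienski olefination: the metallated sulfone adds to the aldehyde, and a Smiles rearrangement with loss of SO2 and the tetrazolone gives the alkene; the potassium counter-ion in DME favours the E isomer. The ester sits on the electrophile, C8' is β to the carbanion and carries no leaving group, so neither self-acylation nor epimerisation is expected.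

Step 15
Reactants: 24 methyl (4R,6E,8S,10S)-8-({[tert-butyl(dimethyl)silyl]oxy}methyl)-4,10-dimethyldodec-6-enoate
Product: 25 (4R,6E,8S,10S)-8-({[tert-butyl(dimethyl)silyl]oxy}methyl)-4,10-dimethyldodec-6-enoic acid
Conditions: LiOH·H2O, THF/MeOH/H2O, 0 °C → rt; then 1 M HCl to pH 4
Reagents that add atoms: lithium hydroxide, [Li+].[OH-]
Why: Saponification of an unhindered methyl ester; no stereocentre is α to a carbonyl at this stage, and the primary silyl ether withstands hydroxide and brief mild acid.

Step 16
Reactants: 25 (4R,6E,8S,10S)-8-({[tert-butyl(dimethyl)silyl]oxy}methyl)-4,10-dimethyldodec-6-enoic acid; 23 (6R)-6-methyloxane-2,4-dione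
Product: 27 (6R)-3-[(4R,6E,8S,10S)-8-({[tert-butyl(dimethyl)silyl]oxy}methyl)-4,10-dimethyldodec-6-enoyl]-4-hydroxy-6-methyl-5,6-dihydro-2H-pyran-2-one, via O-acyl enol ester 26 (not isolated)
Conditions: DCC (1.2 equiv), DMAP (1.5 equiv), CH2Cl2, 0 °C → rt
Reagents that add atoms: none
Why: Steglich-type O-acylation of the enol of 23 followed by DMAP-mediated O-to-C acyl migration (Fries-type) to the hydrogen-bonded 3-acyl enol, the thermodynamic product; this is the established way to 3-acyl-4-hydroxypyranones and 3-acyltetronic acids.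

Step 17
Reactants: 27 (6R)-3-[(4R,6E,8S,10S)-8-({[tert-butyl(dimethyl)silyl]oxy}methyl)-4,10-dimethyldodec-6-enoyl]-4-hydroxy-6-methyl-5,6-dihydro-2H-pyran-2-one
Product: 28 (6R)-4-hydroxy-3-[(4R,6E,8S,10S)-8-(hydroxymethyl)-4,10-dimethyldodec-6-enoyl]-6-methyl-5,6-dihydro-2H-pyran-2-one
Conditions: HF (48% aq.), MeCN, 0 °C → rt
Reagents that add atoms: none
Why: Acidic fluoride cleavage of a primary silyl ether; the medium keeps the tricarbonyl protonated and leaves lactone and alkene untouched, where a basic fluoride source would form the enolate.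

Step 18
Reactants: 28 (6R)-4-hydroxy-3-[(4R,6E,8S,10S)-8-(hydroxymethyl)-4,10-dimethyldodec-6-enoyl]-6-methyl-5,6-dihydro-2H-pyran-2-one
Product: 30 (2S,3E,6R)-9-[(6R)-4-hydroxy-6-methyl-2-oxo-5,6-dihydro-2H-pyran-3-yl]-6-methyl-2-[(2S)-2-methylbutyl]-9-oxonon-3-enoic acid, via C8' aldehyde 29 (not isolated)
Conditions: TEMPO (0.2 equiv), PhI(OAc)2 (2.5 equiv), MeCN/H2O (1:1), 0 °C → rt
Reagents that add atoms: water, O
Why: Oxoammonium oxidation of the primary alcohol to aldehyde 29, whose hydrate is oxidised on to the acid in the same flask. The medium is weakly acidic, so the tricarbonyl stays as the hydrogen-bonded enol, a poor nucleophile, and no base is present to epimerise C8' or shift the alkene.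

## Compound list

1 | 4-methylcyclohexanone | CC1CCC(=O)CC1 | starting material
2 | 1-hydroxy-4-methylcyclohexyl 3-chlorobenzenecarboperoxoate (Criegee adduct) | CC1CCC(O)(OOC(=O)c2cccc(Cl)c2)CC1 | intermediate
3 | (5R)-5-methyloxepan-2-one | O=C1CC[C@@H](C)CCO1 | intermediate
4 | methyl (4R)-6-hydroxy-4-methylhexanoate | COC(=O)CC[C@@H](C)CCO | intermediate
5 | methyl (4R)-4-methyl-6-oxohexanoate | COC(=O)CC[C@@H](C)CC=O | intermediate
6 | (2S)-1-bromo-2-methylbutane | CC[C@H](C)CBr | starting material
7 | diethyl malonate | CCOC(=O)CC(=O)OCC | starting material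
8 | diethyl 2-[(2S)-2-methylbutyl]propanedioate | CC[C@H](C)CC(C(=O)OCC)C(=O)OCC | intermediate
9 | 2-[(2S)-2-methylbutyl]propanedioic acid | CC[C@H](C)CC(C(=O)O)C(=O)O | intermediate
10 | (4S)-4-methylhexanoic acid | CC[C@H](C)CCC(=O)O | intermediate
11 | (4S)-4-benzyl-1,3-oxazolidin-2-one | O=C1N[C@@H](Cc2ccccc2)CO1 | starting material
12 | 2,2-dimethylpropanoic (4S)-4-methylhexanoic anhydride | CC[C@H](C)CCC(=O)OC(=O)C(C)(C)C | intermediate
13 | (4S)-4-benzyl-3-[(4S)-4-methylhexanoyl]-1,3-oxazolidin-2-one | CC[C@H](C)CCC(=O)N1[C@@H](Cc2ccccc2)COC1=O | intermediate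
14 | (4S)-4-benzyl-3-[(2R,4S)-2-(hydroxymethyl)-4-methylhexanoyl]-1,3-oxazolidin-2-one | CC[C@H](C)C[C@H](CO)C(=O)N1[C@@H](Cc2ccccc2)COC1=O | intermediate
15 | (4S)-4-benzyl-3-[(2R,4S)-2-({[tert-butyl(dimethyl)silyl]oxy}methyl)-4-methylhexanoyl]-1,3-oxazolidin-2-one | CC[C@H](C)C[C@H](CO[Si](C)(C)C(C)(C)C)C(=O)N1[C@@H](Cc2ccccc2)COC1=O | intermediate
16 | (2S,4S)-2-({[tert-butyl(dimethyl)silyl]oxy}methyl)-4-methylhexan-1-ol | CC[C@H](C)C[C@@H](CO)CO[Si](C)(C)C(C)(C)C | intermediate
17 | 5-{[(2R,4S)-2-({[tert-butyl(dimethyl)silyl]oxy}methyl)-4-methylhexyl]sulfanyl}-1-phenyl-1H-tetrazole | CC[C@H](C)C[C@@H](CSc1nnnn1-c1ccccc1)CO[Si](C)(C)C(C)(C)C | intermediate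
18 | 5-{[(2R,4S)-2-({[tert-butyl(dimethyl)silyl]oxy}methyl)-4-methylhexyl]sulfonyl}-1-phenyl-1H-tetrazole | CC[C@H](C)C[C@@H](CS(=O)(=O)c1nnnn1-c1ccccc1)CO[Si](C)(C)C(C)(C)C | intermediate
19 | methyl (3R)-3-hydroxybutanoate | C[C@@H](O)CC(=O)OC | starting material
20 | tert-butyl acetate | CC(=O)OC(C)(C)C | starting material
21 | tert-butyl (5R)-5-hydroxy-3-oxohexanoate | C[C@@H](O)CC(=O)CC(=O)OC(C)(C)C | intermediate
22 | (5R)-5-hydroxy-3-oxohexanoic acid | C[C@@H](O)CC(=O)CC(=O)O | intermediate
23 | (6R)-6-methyloxane-2,4-dione | C[C@@H]1CC(=O)CC(=O)O1 | intermediate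
24 | methyl (4R,6E,8S,10S)-8-({[tert-butyl(dimethyl)silyl]oxy}methyl)-4,10-dimethyldodec-6-enoate | CC[C@H](C)C[C@@H](/C=C/C[C@H](C)CCC(=O)OC)CO[Si](C)(C)C(C)(C)C | intermediate
25 | (4R,6E,8S,10S)-8-({[tert-butyl(dimethyl)silyl]oxy}methyl)-4,10-dimethyldodec-6-enoic acid | CC[C@H](C)C[C@@H](/C=C/C[C@H](C)CCC(=O)O)CO[Si](C)(C)C(C)(C)C | intermediate
26 | (2R)-2-methyl-6-oxo-3,6-dihydro-2H-pyran-4-yl (4R,6E,8S,10S)-8-({[tert-butyl(dimethyl)silyl]oxy}methyl)-4,10-dimethyldodec-6-enoate | CC[C@H](C)C[C@@H](/C=C/C[C@H](C)CCC(=O)OC1=CC(=O)O[C@H](C)C1)CO[Si](C)(C)C(C)(C)C | intermediate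
27 | (6R)-3-[(4R,6E,8S,10S)-8-({[tert-butyl(dimethyl)silyl]oxy}methyl)-4,10-dimethyldodec-6-enoyl]-4-hydroxy-6-methyl-5,6-dihydro-2H-pyran-2-one | CC[C@H](C)C[C@@H](/C=C/C[C@H](C)CCC(=O)C1=C(O)C[C@@H](C)OC1=O)CO[Si](C)(C)C(C)(C)C | intermediate
28 | (6R)-4-hydroxy-3-[(4R,6E,8S,10S)-8-(hydroxymethyl)-4,10-dimethyldodec-6-enoyl]-6-methyl-5,6-dihydro-2H-pyran-2-one | CC[C@H](C)C[C@@H](/C=C/C[C@H](C)CCC(=O)C1=C(O)C[C@@H](C)OC1=O)CO | intermediate
29 | (2S,3E,6R)-9-[(6R)-4-hydroxy-6-methyl-2-oxo-5,6-dihydro-2H-pyran-3-yl]-6-methyl-2-[(2S)-2-methylbutyl]-9-oxonon-3-enal | CC[C@H](C)C[C@@H](/C=C/C[C@H](C)CCC(=O)C1=C(O)C[C@@H](C)OC1=O)C=O | intermediate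
30 | (2S,3E,6R)-9-[(6R)-4-hydroxy-6-methyl-2-oxo-5,6-dihydro-2H-pyran-3-yl]-6-methyl-2-[(2S)-2-methylbutyl]-9-oxonon-3-enoic acid | CC[C@H](C)C[C@@H](/C=C/C[C@H](C)CCC(=O)C1=C(O)C[C@@H](C)OC1=O)C(=O)O | target

## Step count and least certain steps

Total: 18 steps in three branches. Longest linear sequence: 13 steps (steps 4–11, then 14–18, from bromide 6).

**Step 1 (key step).** The likely failure is incomplete discrimination between the two enantiotopic ring bonds, or induction in the wrong sense. The C4' epimer formed in this way would travel unseen to the end, because C4' is remote from every other centre. The fallback leaves the desymmetrisation for the chiral pool. It does not set out from a numbered compound: commercial (R)-citronellol F1 takes the place of 1, and the sequence comes back to the route at 4. Acetylation (Ac2O, pyridine) gives (R)-citronellyl acetate F2. Oxidative cleavage of the trisubstituted alkene (RuCl3 cat., NaIO4, MeCN/EtOAc/H2O) gives (4R)-6-(acetyloxy)-4-methylhexanoic acid F3. Heating F3 in MeOH with catalytic H2SO4 esterifies the acid, removes the acetate and delivers 4.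

**Step 18.** The oxidant may attack the enolised tricarbonyl (at C3 or, through the exocyclic enol, at C2'), and the transient aldehyde may epimerise at C8'. The fallback moves the oxidation ahead of the ring: it sets out from 24 and returns at 30.
- Aqueous HF in MeCN frees methyl (4R,6E,8S,10S)-8-(hydroxymethyl)-4,10-dimethyldodec-6-enoate F4.
- TEMPO/PhI(OAc)2 in wet MeCN takes F4 through methyl (4R,6E,8S,10S)-8-formyl-4,10-dimethyldodec-6-enoate F5 to (2S,3E,6R)-9-methoxy-6-methyl-2-[(2S)-2-methylbutyl]-9-oxonon-3-enoic acid F6.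
- tert-Butyl 2,2,2-trichloroacetimidate converts F6 into 1-tert-butyl 9-methyl (2S,3E,6R)-6-methyl-2-[(2S)-2-methylbutyl]non-3-enedioate F7.
- Me3SnOH in 1,2-dichloroethane at 80 °C cleaves the methyl ester alone and gives (4R,6E,8S)-9-tert-butoxy-4-methyl-8-[(2S)-2-methylbutyl]-9-oxonon-6-enoic acid F8.
- DCC/DMAP with 23 leads through 1-tert-butyl 9-[(2R)-2-methyl-6-oxo-3,6-dihydro-2H-pyran-4-yl] (2S,3E,6R)-6-methyl-2-[(2S)-2-methylbutyl]non-3-enedioate F9 to the tert-butyl ester of the target F10 (the same compound as A4).
- CF3CO2H in CH2Cl2 then gives 30.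

**Step 16.** The O-to-C acyl migration may stall at the enol ester, or DMAP may open the lactone before the shift is complete. The fallback builds the ring on the chain instead: it sets out from 25 and returns at 27. Acid 25 is condensed with Meldrum's acid (DCC, DMAP) to give 5-[(4R,6E,8S,10S)-8-({[tert-butyl(dimethyl)silyl]oxy}methyl)-4,10-dimethyldodec-6-enoyl]-2,2-dimethyl-1,3-dioxane-4,6-dione F11. Heating F11 with 19 in toluene gives methyl (3R)-3-{[(6R,8E,10S,12S)-10-({[tert-butyl(dimethyl)silyl]oxy}methyl)-6,12-dimethyl-3-oxotetradec-8-enoyl]oxy}butanoate F12. KOtBu in THF closes F12 by Dieckmann condensation to 27; C8' is not α to a carbonyl here, so the base cannot harm it.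

**Step 14.** The kinetic addition may give incomplete E selectivity, and the Z isomer would be hard to remove. The fallback is the classical two-stage Julia olefination, in which the geometry is set in the elimination: it sets out from 16 (with 5) and returns at 24. PhSSPh/PBu3 gives {[(2R,4S)-2-({[tert-butyl(dimethyl)silyl]oxy}methyl)-4-methylhexyl]sulfanyl}benzene F13. Molybdate/H2O2 gives the sulfone {[(2R,4S)-2-({[tert-butyl(dimethyl)silyl]oxy}methyl)-4-methylhexyl]sulfonyl}benzene F14. nBuLi (THF, −78 °C), addition to 5 and trapping with Ac2O give methyl (4R,8R,10S)-6-(acetyloxy)-7-(benzenesulfonyl)-8-({[tert-butyl(dimethyl)silyl]oxy}methyl)-4,10-dimethyldodecanoate F15 as a mixture at C6 and C7. Sodium amalgam (Na2HPO4, MeOH/THF, −20 °C) eliminates F15 to 24.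

## Further compounds

F1 | step 1 | (3R)-3,7-dimethyloct-6-en-1-ol ((R)-citronellol) | CC(C)=CCC[C@@H](C)CCO
F2 | step 1 | (3R)-3,7-dimethyloct-6-en-1-yl acetate | CC(C)=CCC[C@@H](C)CCOC(C)=O
F3 | step 1 | (4R)-6-(acetyloxy)-4-methylhexanoic acid | OC(=O)CC[C@@H](C)CCOC(C)=O
F4 | step 18 | methyl (4R,6E,8S,10S)-8-(hydroxymethyl)-4,10-dimethyldodec-6-enoate | CC[C@H](C)C[C@@H](/C=C/C[C@H](C)CCC(=O)OC)CO
F5 | step 18 | methyl (4R,6E,8S,10S)-8-formyl-4,10-dimethyldodec-6-enoate | CC[C@H](C)C[C@@H](/C=C/C[C@H](C)CCC(=O)OC)C=O
F6 | step 18 | (2S,3E,6R)-9-methoxy-6-methyl-2-[(2S)-2-methylbutyl]-9-oxonon-3-enoic acid | CC[C@H](C)C[C@@H](/C=C/C[C@H](C)CCC(=O)OC)C(=O)O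
F7 | step 18 | 1-tert-butyl 9-methyl (2S,3E,6R)-6-methyl-2-[(2S)-2-methylbutyl]non-3-enedioate | CC[C@H](C)C[C@@H](/C=C/C[C@H](C)CCC(=O)OC)C(=O)OC(C)(C)C
F8 | step 18 | (4R,6E,8S)-9-tert-butoxy-4-methyl-8-[(2S)-2-methylbutyl]-9-oxonon-6-enoic acid | CC[C@H](C)C[C@@H](/C=C/C[C@H](C)CCC(=O)O)C(=O)OC(C)(C)C
F9 | step 18 | 1-tert-butyl 9-[(2R)-2-methyl-6-oxo-3,6-dihydro-2H-pyran-4-yl] (2S,3E,6R)-6-methyl-2-[(2S)-2-methylbutyl]non-3-enedioate | CC[C@H](C)C[C@@H](/C=C/C[C@H](C)CCC(=O)OC1=CC(=O)O[C@H](C)C1)C(=O)OC(C)(C)C
F10 | step 18 | tert-butyl (2S,3E,6R)-9-[(6R)-4-hydroxy-6-methyl-2-oxo-5,6-dihydro-2H-pyran-3-yl]-6-methyl-2-[(2S)-2-methylbutyl]-9-oxonon-3-enoate | CC[C@H](C)C[C@@H](/C=C/C[C@H](C)CCC(=O)C1=C(O)C[C@@H](C)OC1=O)C(=O)OC(C)(C)C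
F11 | step 16 | 5-[(4R,6E,8S,10S)-8-({[tert-butyl(dimethyl)silyl]oxy}methyl)-4,10-dimethyldodec-6-enoyl]-2,2-dimethyl-1,3-dioxane-4,6-dione | CC[C@H](C)C[C@@H](/C=C/C[C@H](C)CCC(=O)C1C(=O)OC(C)(C)OC1=O)CO[Si](C)(C)C(C)(C)C
F12 | step 16 | methyl (3R)-3-{[(6R,8E,10S,12S)-10-({[tert-butyl(dimethyl)silyl]oxy}methyl)-6,12-dimethyl-3-oxotetradec-8-enoyl]oxy}butanoate | CC[C@H](C)C[C@@H](/C=C/C[C@H](C)CCC(=O)CC(=O)O[C@H](C)CC(=O)OC)CO[Si](C)(C)C(C)(C)C
F13 | step 14 | {[(2R,4S)-2-({[tert-butyl(dimethyl)silyl]oxy}methyl)-4-methylhexyl]sulfanyl}benzene | CC[C@H](C)C[C@@H](CSc1ccccc1)CO[Si](C)(C)C(C)(C)C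
F14 | step 14 | {[(2R,4S)-2-({[tert-butyl(dimethyl)silyl]oxy}methyl)-4-methylhexyl]sulfonyl}benzene | CC[C@H](C)C[C@@H](CS(=O)(=O)c1ccccc1)CO[Si](C)(C)C(C)(C)C
F15 | step 14 | methyl (4R,8R,10S)-6-(acetyloxy)-7-(benzenesulfonyl)-8-({[tert-butyl(dimethyl)silyl]oxy}methyl)-4,10-dimethyldodecanoate | CC[C@H](C)C[C@H](CO[Si](C)(C)C(C)(C)C)C(S(=O)(=O)c1ccccc1)C(OC(C)=O)C[C@H](C)CCC(=O)OC
A1 | alternative 1 | (2S,3E,6R)-6,10-dimethyl-2-[(2S)-2-methylbutyl]undeca-3,9-dien-1-ol | CC[C@H](C)C[C@@H](/C=C/C[C@H](C)CCC=C(C)C)CO
A2 | alternative 1 | tributyl({[(6R,8S,9Z,12S)-2,6,12-trimethyltetradeca-2,9-dien-8-yl]oxy}methyl)stannane | CC[C@H](C)C/C=C\[C@@H](OC[Sn](CCCC)(CCCC)CCCC)C[C@H](C)CCC=C(C)C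
A3 | alternative 1 | (3R)-3,7-dimethyloct-6-enal ((R)-citronellal) | CC(C)=CCC[C@@H](C)CC=O
A4 | alternative 2 | tert-butyl (2S,3E,6R)-9-[(6R)-4-hydroxy-6-methyl-2-oxo-5,6-dihydro-2H-pyran-3-yl]-6-methyl-2-[(2S)-2-methylbutyl]-9-oxonon-3-enoate | CC[C@H](C)C[C@@H](/C=C/C[C@H](C)CCC(=O)C1=C(O)C[C@@H](C)OC1=O)C(=O)OC(C)(C)C
A5 | alternative 2 | 1-tert-butyl 11-[(2R)-4-methoxy-4-oxobutan-2-yl] (2S,3E,6R)-6-methyl-2-[(2S)-2-methylbutyl]-9-oxoundec-3-enedioate | CC[C@H](C)C[C@@H](/C=C/C[C@H](C)CCC(=O)CC(=O)O[C@H](C)CC(=O)OC)C(=O)OC(C)(C)C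
A6 | alternative 3 | tert-butyl (2S,3E,6S,7E)-9-[(6R)-4-hydroxy-6-methyl-2-oxo-5,6-dihydro-2H-pyran-3-yl]-6-methyl-2-[(2S)-2-methylbutyl]-9-oxonona-3,7-dienoate | CC[C@H](C)C[C@@H](/C=C/C[C@H](C)/C=C/C(=O)C1=C(O)C[C@@H](C)OC1=O)C(=O)OC(C)(C)C
A7 | alternative 3 | diethyl {2-[(6R)-4-hydroxy-6-methyl-2-oxo-5,6-dihydro-2H-pyran-3-yl]-2-oxoethyl}phosphonate | CCOP(=O)(OCC)CC(=O)C1=C(O)C[C@@H](C)OC1=O
A8 | alternative 3 | tert-butyl (2S,3E,6S)-6-methyl-2-[(2S)-2-methylbutyl]-7-oxohept-3-enoate | CC[C@H](C)C[C@@H](/C=C/C[C@H](C)C=O)C(=O)OC(C)(C)C
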